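Ring C of the target is a β-aryloxy ketone: O1 is a phenolic oxygen of ring A sitting ortho to the C4 acyl carbon, and C2 is the benzylic carbon β to that carbonyl. Everything rests on the O1–C2 disconnection, which copies chalcone isomerase: a cinchona-derived bifunctional thiourea closes the pyranone ring of a 2'-hydroxychalcone by enantioselective 6-endo oxa-Michael addition, making the O1–C2 bond and the only stereocentre (C2, S) in one operation. The precursor is an (E)-chalcone from a Claisen–Schmidt condensation, whose second ortho oxygen (the future O5, next to the prenyl group) is masked as a MOM ether, so only the phenol flanked by C8–H can cyclise.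

Key step: step 6

Assumption: the quinidine-derived thiourea is taken to give the (2S) flavanone by analogy with cinchona-thiourea oxa-Michael cyclisations of related o-hydroxyaryl enones; the facial sense belongs to the catalyst series, so the pseudoenantiomeric quinine-derived catalyst would be used if the opposite sense were found.

Step 1
Reactants: 1 1-(2,6-dihydroxy-4-methoxyphenyl)ethanone; 2 chloromethyl methyl ether
Product: 3 1-[2-hydroxy-4-methoxy-6-(methoxymethoxy)phenyl]ethanone
Conditions: MOMCl (1.05 equiv), i-Pr2NEt, CH2Cl2, 0 °C → rt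
Reagents that add atoms: chloromethyl methyl ether (2), COCCl
Why: Williamson-type O-alkylation (MOM protection); 1 is symmetrical, so either hydroxyl gives the same ether, and the second hydroxyl should stay free because it is locked in a hydrogen bond to the ketone.

Step 2
Reactants: 3 1-[2-hydroxy-4-methoxy-6-(methoxymethoxy)phenyl]ethanone; 4 prenyl bromide (1-bromo-3-methylbut-2-ene)
Product: 5 1-[4-methoxy-2-(methoxymethoxy)-6-(3-methylbut-2-enyloxy)phenyl]ethanone
Conditions: prenyl bromide (1.3 equiv), K2CO3, acetone, reflux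
Reagents that add atoms: prenyl bromide (4), CC(C)=CCBr
Why: Williamson ether synthesis; the chelated phenoxide formed by K2CO3 in hot acetone should be alkylated on oxygen by the primary allylic bromide in an SN2 reaction.

Step 3
Reactants: 5 1-[4-methoxy-2-(methoxymethoxy)-6-(3-methylbut-2-enyloxy)phenyl]ethanone
Product: 8 1-[6-hydroxy-4-methoxy-2-(methoxymethoxy)-3-(3-methylbut-2-enyl)phenyl]ethanone, via ortho-dienone 6 (not isolated), via para-dienone 7 (not isolated)
Conditions: N,N-diethylaniline, 200 °C, Ar
Reagents that add atoms: none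
Why: Aromatic Claisen rearrangement followed by Cope rearrangement (para-Claisen–Cope); the first [3,3] shift to the only free ortho carbon gives the crowded ortho-dienone, the second [3,3] shift carries the allyl unit, restored to a normal prenyl group, to the para carbon between OMe and OMOM, and tautomerisation returns the phenol flanked by C–H.

Step 4
Reactants: 9 3,4-dimethoxybenzaldehyde (veratraldehyde); 10 geranyl bromide ((2E)-1-bromo-3,7-dimethylocta-2,6-diene)
Product: 14 2-[(2E)-3,7-dimethylocta-2,6-dienyl]-3,4-dimethoxybenzaldehyde, via lithium α-amino alkoxide 11 (not isolated), via C2-aryllithium 12 (not isolated), via geranylated α-amino alkoxide 13 (not isolated)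
Conditions: LiN(Me)CH2CH2NMe2 (from N,N,N'-trimethylethylenediamine and n-BuLi), THF, −20 °C; n-BuLi (3 equiv), −20 °C, 20 h; CuBr·SMe2 (20 mol %), geranyl bromide (4 equiv), −78 °C → rt; H2O
Reagents that add atoms: geranyl bromide (10), BrC/C=C(\C)CCC=C(C)C
Why: Comins in situ protection and directed ortho-lithiation; the α-amino alkoxide and the C3 methoxy group should together direct lithiation to C2, copper-catalysed SN2 allylation at the primary carbon of geranyl bromide keeps the E geometry, and water releases the aldehyde.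

Step 5
Reactants: 8 1-[6-hydroxy-4-methoxy-2-(methoxymethoxy)-3-(3-methylbut-2-enyl)phenyl]ethanone; 14 2-[(2E)-3,7-dimethylocta-2,6-dienyl]-3,4-dimethoxybenzaldehyde
Product: 16 (2E)-3-{2-[(2E)-3,7-dimethylocta-2,6-dienyl]-3,4-dimethoxyphenyl}-1-[6-hydroxy-4-methoxy-2-(methoxymethoxy)-3-(3-methylbut-2-enyl)phenyl]prop-2-en-1-one, via aldol adduct 15 (not isolated)
Conditions: KOH (50% aq.), EtOH, 0 °C → rt; then cold AcOH to pH 6
Reagents that add atoms: none
Why: Claisen–Schmidt (crossed aldol) condensation; the ketone enolate adds to the non-enolisable aldehyde and E1cB dehydration gives the conjugated E-enone, whose phenoxide resists ring closure in strong base, so cold neutralisation should deliver the open chalcone.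

Step 6
Reactants: 16 (2E)-3-{2-[(2E)-3,7-dimethylocta-2,6-dienyl]-3,4-dimethoxyphenyl}-1-[6-hydroxy-4-methoxy-2-(methoxymethoxy)-3-(3-methylbut-2-enyl)phenyl]prop-2-en-1-one
Product: 17 (2S)-2-{2-[(2E)-3,7-dimethylocta-2,6-dienyl]-3,4-dimethoxyphenyl}-7-methoxy-5-(methoxymethoxy)-6-(3-methylbut-2-enyl)-2,3-dihydro-4H-chromen-4-one
Conditions: N-[3,5-bis(trifluoromethyl)phenyl]-N'-[(9R)-6'-methoxycinchonan-9-yl]thiourea (quinidine-derived, 20 mol %), toluene, 4 Å MS, 25 °C, stopped at full conversion
Reagents that add atoms: none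
Why: The quinuclidine nitrogen of the catalyst deprotonates the C6' phenol, which is acidified by the ortho carbonyl, while the thiourea N–H bonds hold the enone carbonyl, so the phenoxide oxygen adds to the β-carbon inside a chiral ion pair and the enol is then protonated at C3. The closest known reaction type is the asymmetric intramolecular oxa-Michael addition of 2'-hydroxychalcones under cinchona-type bifunctional catalysis, the laboratory counterpart of chalcone isomerase. Ring C closes in the 6-endo-trig mode. The C2 stereocentre is under catalyst control alone, since the substrate has no other stereogenic element: the catalyst exposes the face of the β-carbon that leads to (S). The step needs regioselectivity between the two ortho oxygens, secured by the MOM ether on the oxygen next to the prenyl group, and enantioselectivity that is not eroded by retro-Michael opening, secured by the weak tertiary-amine base, the non-polar solvent and the 6'-alkoxy group, which biases the equilibrium towards the flavanone.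

Step 7
Reactants: 17 (2S)-2-{2-[(2E)-3,7-dimethylocta-2,6-dienyl]-3,4-dimethoxyphenyl}-7-methoxy-5-(methoxymethoxy)-6-(3-methylbut-2-enyl)-2,3-dihydro-4H-chromen-4-one
Product: 18 (2S)-2-{2-[(2E)-3,7-dimethylocta-2,6-dienyl]-3,4-dimethoxyphenyl}-5-hydroxy-7-methoxy-6-(3-methylbut-2-enyl)-2,3-dihydro-4H-chromen-4-one
Conditions: HCl (1 M), MeOH, 0 °C → rt
Reagents that add atoms: none
Why: Acid-catalysed acetal methanolysis; the MOM ether peri to the C4 carbonyl should cleave under mild conditions, the freed 5-OH is held by a hydrogen bond to the carbonyl, and cold dilute acid is not expected to open ring C, so the C2 configuration should be retained.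

Compound list
1 | 1-(2,6-dihydroxy-4-methoxyphenyl)ethanone | CC(=O)c1c(O)cc(OC)cc1O | starting material
2 | chloromethyl methyl ether | COCCl | starting material
3 | 1-[2-hydroxy-4-methoxy-6-(methoxymethoxy)phenyl]ethanone | CC(=O)c1c(O)cc(OC)cc1OCOC | intermediate
4 | prenyl bromide (1-bromo-3-methylbut-2-ene) | CC(C)=CCBr | starting material
5 | 1-[4-methoxy-2-(methoxymethoxy)-6-(3-methylbut-2-enyloxy)phenyl]ethanone | CC(=O)c1c(OCC=C(C)C)cc(OC)cc1OCOC | intermediate
6 | 2-acetyl-5-methoxy-3-(methoxymethoxy)-6-(2-methylbut-3-en-2-yl)cyclohexa-2,4-dien-1-one (ortho-dienone, not isolated) | CC(=O)C1=C(OCOC)C=C(OC)C(C(C)(C)C=C)C1=O | intermediate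
7 | 2-acetyl-5-methoxy-3-(methoxymethoxy)-4-(3-methylbut-2-enyl)cyclohexa-2,5-dien-1-one (para-dienone, not isolated) | CC(=O)C1=C(OCOC)C(CC=C(C)C)C(OC)=CC1=O | intermediate
8 | 1-[6-hydroxy-4-methoxy-2-(methoxymethoxy)-3-(3-methylbut-2-enyl)phenyl]ethanone | CC(=O)c1c(O)cc(OC)c(CC=C(C)C)c1OCOC | intermediate
9 | 3,4-dimethoxybenzaldehyde (veratraldehyde) | COc1ccc(C=O)cc1OC | starting material
10 | geranyl bromide ((2E)-1-bromo-3,7-dimethylocta-2,6-diene) | BrC/C=C(\C)CCC=C(C)C | starting material
11 | lithium (3,4-dimethoxyphenyl){[2-(dimethylamino)ethyl](methyl)amino}methanolate (lithium α-amino alkoxide, not isolated) | COc1ccc(C(O[Li])N(C)CCN(C)C)cc1OC | intermediate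
12 | C2-lithiated lithium α-amino alkoxide of veratraldehyde (not isolated) | COc1ccc(C(O[Li])N(C)CCN(C)C)c([Li])c1OC | intermediate
13 | lithium α-amino alkoxide of 2-geranyl-3,4-dimethoxybenzaldehyde (not isolated) | COc1ccc(C(O[Li])N(C)CCN(C)C)c(C/C=C(\C)CCC=C(C)C)c1OC | intermediate
14 | 2-[(2E)-3,7-dimethylocta-2,6-dienyl]-3,4-dimethoxybenzaldehyde | COc1ccc(C=O)c(C/C=C(\C)CCC=C(C)C)c1OC | intermediate
15 | 3-{2-[(2E)-3,7-dimethylocta-2,6-dienyl]-3,4-dimethoxyphenyl}-3-hydroxy-1-[6-hydroxy-4-methoxy-2-(methoxymethoxy)-3-(3-methylbut-2-enyl)phenyl]propan-1-one (racemic aldol adduct, not isolated) | CC(C)=CCc1c(OC)cc(O)c(C(=O)CC(O)c2ccc(OC)c(OC)c2C/C=C(\C)CCC=C(C)C)c1OCOC | intermediate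
16 | (2E)-3-{2-[(2E)-3,7-dimethylocta-2,6-dienyl]-3,4-dimethoxyphenyl}-1-[6-hydroxy-4-methoxy-2-(methoxymethoxy)-3-(3-methylbut-2-enyl)phenyl]prop-2-en-1-one | CC(C)=CCc1c(OC)cc(O)c(C(=O)/C=C/c2ccc(OC)c(OC)c2C/C=C(\C)CCC=C(C)C)c1OCOC | intermediate
17 | (2S)-2-{2-[(2E)-3,7-dimethylocta-2,6-dienyl]-3,4-dimethoxyphenyl}-7-methoxy-5-(methoxymethoxy)-6-(3-methylbut-2-enyl)-2,3-dihydro-4H-chromen-4-one | COc1cc2c(c(OCOC)c1CC=C(C)C)C(=O)C[C@@H](c1ccc(OC)c(OC)c1C/C=C(\C)CCC=C(C)C)O2 | intermediate
18 | (2S)-2-{2-[(2E)-3,7-dimethylocta-2,6-dienyl]-3,4-dimethoxyphenyl}-5-hydroxy-7-methoxy-6-(3-methylbut-2-enyl)-2,3-dihydro-4H-chromen-4-one | COc1cc2c(c(O)c1CC=C(C)C)C(=O)C[C@@H](c1ccc(OC)c(OC)c1C/C=C(\C)CCC=C(C)C)O2 | target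

Total step count: 7. Longest linear sequence: 6 steps (steps 1, 2, 3, 5, 6, 7); step 4 supplies the aldehyde for step 5.

Steps most likely to fail

Step 6. The unactivated enone is a weak acceptor and the ortho-geranyl aryl group crowds the β-carbon, so addition may stall or proceed with poor facial discrimination, and long exposure to the amine may erode the ee by retro-Michael opening. The fallback sets out from acetophenone 8 and activates the acceptor with a removable ester. C-acylation of the lithium dianion of 8 (LiHMDS, THF, −78 °C) with Boc2O should give the tert-butyl β-keto ester F1 (any aryl carbonate formed at the phenol being cleaved with K2CO3 in MeOH). Knoevenagel condensation of F1 with aldehyde 14 (piperidine, AcOH, toluene, 4 Å MS) should give the alkylidene β-keto ester F2 as an E/Z mixture. The same type of bifunctional thiourea in toluene at −25 °C should close ring C by the known oxa-Michael addition to the doubly activated alkene, giving the 3-(tert-butoxycarbonyl)flavanone F3. TsOH in toluene at 80 °C then removes the ester by dealkylation and decarboxylation, and the fallback comes back to the route at 17.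

Step 4. The excess n-butyllithium and lithium amide carried into the alkylation consume geranyl bromide, and the hindered aryllithium may alkylate slowly, partly at the tertiary γ-terminus (SN2'), or lithiation may be incomplete. The fallback sets out from geranyl bromide 10 and replaces the organolithium alkylation by a cross-coupling. Borylation of 10 with B2pin2 and Pd2(dba)3 (a zerovalent palladium source) in THF should give the linear (E)-geranylboronic acid pinacol ester F4. α-Selective Suzuki–Miyaura coupling of F4 with commercial 2-bromo-3,4-dimethoxybenzaldehyde (COc1ccc(C=O)c(Br)c1OC), using Pd(OAc)2, a bulky biarylphosphine and K3PO4 in THF/H2O at 40 °C, comes back to the route at 14.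

Step 3. The ortho-dienone may tautomerise before the Cope shift, which would leave the 1,1-dimethylallyl group on the ortho carbon, and the MOM or prenyl group may be lost thermally at 200 °C. The fallback sets out from 1 and installs the prenyl group directly, then differentiates the two hydroxyls by protecting groups. C-prenylation of 1 with prenyl bromide 4 in 10% aqueous KOH at 0 °C should give 1-[2,6-dihydroxy-4-methoxy-3-(3-methylbut-2-enyl)phenyl]ethanone F5. Silylation of the less hindered hydroxyl, the one flanked by C–H (TBSCl, imidazole, DMF, 0 °C), should give the mono-TBS ether F6. MOM protection of the remaining hindered hydroxyl (MOMCl, i-Pr2NEt, CH2Cl2) should give the TBS/MOM diether F7. Desilylation with TBAF buffered with AcOH in THF at 0 °C comes back to the route at 8.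

Further compounds
F1 | step 6 | tert-butyl 3-[6-hydroxy-4-methoxy-2-(methoxymethoxy)-3-(3-methylbut-2-enyl)phenyl]-3-oxopropanoate | CC(C)=CCc1c(OC)cc(O)c(C(=O)CC(=O)OC(C)(C)C)c1OCOC
F2 | step 6 | tert-butyl 3-{2-[(2E)-3,7-dimethylocta-2,6-dienyl]-3,4-dimethoxyphenyl}-2-[6-hydroxy-4-methoxy-2-(methoxymethoxy)-3-(3-methylbut-2-enyl)benzoyl]prop-2-enoate (E/Z mixture) | CC(C)=CCc1c(OC)cc(O)c(C(=O)C(=Cc2ccc(OC)c(OC)c2C/C=C(\C)CCC=C(C)C)C(=O)OC(C)(C)C)c1OCOC
F3 | step 6 | tert-butyl (2S)-2-{2-[(2E)-3,7-dimethylocta-2,6-dienyl]-3,4-dimethoxyphenyl}-7-methoxy-5-(methoxymethoxy)-6-(3-methylbut-2-enyl)-4-oxo-3,4-dihydro-2H-chromene-3-carboxylate (C3 epimers) | COc1cc2c(c(OCOC)c1CC=C(C)C)C(=O)C(C(=O)OC(C)(C)C)[C@@H](c1ccc(OC)c(OC)c1C/C=C(\C)CCC=C(C)C)O2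
F4 | step 4 | 2-[(2E)-3,7-dimethylocta-2,6-dienyl]-4,4,5,5-tetramethyl-1,3,2-dioxaborolane | CC(C)=CCC/C(C)=C/CB1OC(C)(C)C(C)(C)O1
F5 | step 3 | 1-[2,6-dihydroxy-4-methoxy-3-(3-methylbut-2-enyl)phenyl]ethanone | CC(=O)c1c(O)cc(OC)c(CC=C(C)C)c1O
F6 | step 3 | 1-[6-(tert-butyldimethylsilyloxy)-2-hydroxy-4-methoxy-3-(3-methylbut-2-enyl)phenyl]ethanone | CC(=O)c1c(O[Si](C)(C)C(C)(C)C)cc(OC)c(CC=C(C)C)c1O
F7 | step 3 | 1-[6-(tert-butyldimethylsilyloxy)-4-methoxy-2-(methoxymethoxy)-3-(3-methylbut-2-enyl)phenyl]ethanone | CC(=O)c1c(O[Si](C)(C)C(C)(C)C)cc(OC)c(CC=C(C)C)c1OCOC
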